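**Retrosynthetic overview**
1. The C-8 prenyl group comes last, by cross-metathesis of an 8-allyl group. The allyl group is placed by Claisen rearrangement of the 7-O-allyl ether (C-6 is blocked).
2. The furan ring (C-2–O–C-2') is closed by oxidative cyclisation of a 2'-hydroxyisoflavone.
3. The pyranone ring comes from a chalcone: 1,2-aryl shift with Tl(NO3)3 to an acetal, then acid ring closure.
4. The key C–C bond is made by Claisen–Schmidt aldol condensation of the ring A methyl ketone 6 with the ring B aldehyde 15.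
5. Ring order: the two 2,2-dimethylchroman rings first (prenal annulation of each phenol, then hydrogenation), then the pyranone, then the furan.

Assumption: the SMILES holds no stereocentre and no stereogenic double bond, so the target is achiral and no absolute configuration has to be controlled.

Notation: from 19 on, isoflavone numbering is used. "Bis(dihydropyrano)" means the rings 5-O–CMe2–CH2–CH2–C-6 (ring A) and 4'-O–CMe2–CH2–CH2–C-3' (ring B).

**Ring A fragment**

Step 1
Reactants: 1 2,4,6-trihydroxyacetophenone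
Product: 2 1-[2,6-dihydroxy-4-(methoxymethoxy)phenyl]ethanone
Conditions: MOMCl (1.0 equiv), K2CO3 (1.0 equiv), acetone, 0 °C to rt
Reagents that add atoms: chloromethyl methyl ether (MOMCl) COCCl
Why: Williamson-type O-alkylation takes the 4-OH first because it is the most acidic hydroxyl and the only one that cannot hydrogen-bond to the acetyl group, and the minor bis-ether and recovered 1 are removed by chromatography.

Step 2
Reactants: 2 1-[2,6-dihydroxy-4-(methoxymethoxy)phenyl]ethanone; 3 3-methylbut-2-enal (prenal)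
Product: 5 1-[7-hydroxy-5-(methoxymethoxy)-2,2-dimethyl-2H-chromen-8-yl]ethanone, via ortho-quinone methide 4 (not isolated)
Conditions: ethylenediammonium diacetate (20 mol %), toluene, 110 °C
Reagents that add atoms: none
Why: In this domino Knoevenagel condensation/oxa-6π-electrocyclisation the two free OH groups and the two ring CH positions of 2 are equivalent by symmetry, so only the 8-acetyl chromene can form, and the last OH is chelated, which stops a second annulation.

Step 3
Reactants: 5 1-[7-hydroxy-5-(methoxymethoxy)-2,2-dimethyl-2H-chromen-8-yl]ethanone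
Product: 6 1-[7-hydroxy-5-(methoxymethoxy)-2,2-dimethylchroman-8-yl]ethanone
Conditions: H2 (1 atm), 10% Pd/C, EtOAc, rt
Reagents that add atoms: none
Why: Catalytic hydrogenation saturates the styrene-type chromene double bond long before the chelated aryl ketone, and the MOM ether is inert.

**Ring B fragment**

Step 4
Reactants: 7 2,4-dihydroxybenzaldehyde; 3 3-methylbut-2-enal (prenal)
Product: 9 5-hydroxy-2,2-dimethyl-2H-chromene-6-carbaldehyde, via ortho-quinone methide 8 (not isolated)
Conditions: ethylenediammonium diacetate (10 mol %), toluene, 110 °C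
Reagents that add atoms: none
Why: In the same domino Knoevenagel/oxa-6π-electrocyclisation, C-3 between the two hydroxyls is the most nucleophilic carbon and the non-chelated 4-OH closes the ring, which gives the angular 5-hydroxy-6-formyl chromene.

Step 5
Reactants: 9 5-hydroxy-2,2-dimethyl-2H-chromene-6-carbaldehyde
Product: 10 5-hydroxy-2,2-dimethylchroman-6-carbaldehyde
Conditions: H2 (1 atm), 10% Pd/C, EtOAc, rt, stopped after 1 equiv H2
Reagents that add atoms: none
Why: Catalytic hydrogenation of the conjugated chromene alkene is much faster than reduction of the chelated, electron-rich aldehyde.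

Step 6
Reactants: 10 5-hydroxy-2,2-dimethylchroman-6-carbaldehyde
Product: 11 8-bromo-5-hydroxy-2,2-dimethylchroman-6-carbaldehyde
Conditions: NBS (1.0 equiv), MeCN, 0 °C, dark
Reagents that add atoms: N-bromosuccinimide O=C1CCC(=O)N1Br
Why: In this electrophilic aromatic bromination C-8 is para to the free 5-OH and ortho to the ring oxygen, while C-7 is meta to both and ortho to the formyl group, so only C-8 is attacked.

Step 7
Reactants: 11 8-bromo-5-hydroxy-2,2-dimethylchroman-6-carbaldehyde
Product: 12 8-bromo-5-(methoxymethoxy)-2,2-dimethylchroman-6-carbaldehyde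
Conditions: MOMCl, K2CO3, DMF, 0 °C to rt
Reagents that add atoms: chloromethyl methyl ether (MOMCl) COCCl
Why: Williamson-type O-alkylation in a polar solvent breaks the chelate and masks the phenol as a base-stable acetal that acid removes later.

Step 8
Reactants: 12 8-bromo-5-(methoxymethoxy)-2,2-dimethylchroman-6-carbaldehyde
Product: 13 5-(methoxymethoxy)-2,2-dimethyl-8-(4,4,5,5-tetramethyl-1,3,2-dioxaborolan-2-yl)chroman-6-carbaldehyde
Conditions: B2pin2, Pd(dppf)Cl2 (5 mol %), KOAc, 1,4-dioxane, 90 °C
Reagents that add atoms: bis(pinacolato)diboron CC1(C)OB(OC1(C)C)B1OC(C)(C)C(C)(C)O1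
Why: The Miyaura borylation (oxidative addition of the aryl bromide to zerovalent palladium, acetate-assisted transmetalation, reductive elimination) tolerates the aldehyde and the MOM ether.

Step 9
Reactants: 13 5-(methoxymethoxy)-2,2-dimethyl-8-(4,4,5,5-tetramethyl-1,3,2-dioxaborolan-2-yl)chroman-6-carbaldehyde
Product: 14 8-hydroxy-5-(methoxymethoxy)-2,2-dimethylchroman-6-carbaldehyde
Conditions: NaBO3·4H2O, THF/H2O, rt
Reagents that add atoms: sodium perborate [Na+].[O-]OB=O
Why: Boronate oxidation (peroxide attack on boron, then 1,2-aryl shift to oxygen) is fast at room temperature, whereas a Dakin reaction of the aldehyde is slow because no free ortho or para phenol is present.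

Step 10
Reactants: 14 8-hydroxy-5-(methoxymethoxy)-2,2-dimethylchroman-6-carbaldehyde
Product: 15 8-(benzyloxy)-5-(methoxymethoxy)-2,2-dimethylchroman-6-carbaldehyde
Conditions: BnBr, K2CO3, DMF, rt
Reagents that add atoms: benzyl bromide BrCc1ccccc1
Why: Williamson ether synthesis on the only free phenol gives a group that survives base, thallium nitrate, acid and DDQ and leaves by hydrogenolysis.

**Fragment union and end game**

Step 11
Reactants: 6 1-[7-hydroxy-5-(methoxymethoxy)-2,2-dimethylchroman-8-yl]ethanone; 15 8-(benzyloxy)-5-(methoxymethoxy)-2,2-dimethylchroman-6-carbaldehyde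
Product: 17 (E)-3-[8-(benzyloxy)-5-(methoxymethoxy)-2,2-dimethylchroman-6-yl]-1-[7-hydroxy-5-(methoxymethoxy)-2,2-dimethylchroman-8-yl]prop-2-en-1-one, via aldol adduct 16 (not isolated)
Conditions: KOH, EtOH/H2O, rt, 48 h
Reagents that add atoms: none
Why: In this Claisen–Schmidt aldol condensation only 6 can form an enolate and only 15 is an aldehyde, so the cross-coupling is unambiguous, the racemic carbinol centre of 16 vanishes on E1cB loss of water, and the conjugated E-alkene results.

Step 12
Reactants: 17 the (E)-chalcone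
Product: 18 (±)-2-[8-(benzyloxy)-5-(methoxymethoxy)-2,2-dimethylchroman-6-yl]-1-[7-hydroxy-5-(methoxymethoxy)-2,2-dimethylchroman-8-yl]-3,3-dimethoxypropan-1-one
Conditions: Tl(NO3)3·3H2O (1.1 equiv), MeOH/HC(OMe)3, 0 °C to rt
Reagents that add atoms: methanol CO
Why: In this oxidative 1,2-aryl migration trivalent thallium adds to the enone, the very electron-rich ring B shifts from C-β to C-α as monovalent thallium leaves, methanol traps the oxocarbenium ion as the acetal, and the new centre is racemic and is erased in step 13.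

Step 13
Reactants: 18 the (±)-dimethyl acetal
Product: 20 5'-benzyloxy-7,2'-dihydroxy-bis(dihydropyrano)isoflavone, via bis-MOM isoflavone 19 (not isolated)
Conditions: conc. HCl (cat.), MeOH, 55 °C
Reagents that add atoms: none
Why: Acid-catalysed acetal ionisation lets the ring A phenol close the pyranone with loss of two methanol (isoflavone ring closure), then acetal exchange with methanol removes both MOM groups, while the benzyl ether and the chroman rings survive this mild acid.

Step 14
Reactants: 20 5'-benzyloxy-7,2'-dihydroxy-bis(dihydropyrano)isoflavone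
Product: 21 5'-benzyloxy-7-hydroxy-bis(dihydropyrano)coumaronochromone (2-O-2' furan bridge closed)
Conditions: DDQ (1.2 equiv), dry 1,4-dioxane, rt
Reagents that add atoms: none
Why: In this oxidative cyclodehydrogenation the 2'-OH adds to C-2 of the chromone in an intramolecular oxa-Michael step, and DDQ then takes the hydride from the doubly oxygen-stabilised C-2 and the proton from C-3, which aromatises the new furan.

Step 15
Reactants: 21 5'-benzyloxy-7-hydroxy-bis(dihydropyrano)coumaronochromone
Product: 22 7,5'-dihydroxy-bis(dihydropyrano)coumaronochromone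
Conditions: H2 (1 atm), 10% Pd/C, THF/MeOH, rt
Reagents that add atoms: none
Why: Hydrogenolysis cleaves the benzyl ether before any alkene is present, and the fully substituted aromatic core is not reduced.

Step 16
Reactants: 22 7,5'-dihydroxy-bis(dihydropyrano)coumaronochromone; 23 allyl bromide
Product: 24 7-allyloxy-5'-hydroxy-bis(dihydropyrano)coumaronochromone
Conditions: K2CO3 (1.0 equiv), allyl bromide (1.0 equiv), DMF, 0 °C to rt
Reagents that add atoms: none
Why: This Williamson ether synthesis runs under acidity control, because the 7-OH is a vinylogous acid conjugated to the C-4 carbonyl (pKa about 7.5) and is deprotonated by one equivalent of base ahead of the guaiacol-type 5'-OH (pKa about 10).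

Step 17
Reactants: 24 7-allyloxy-5'-hydroxy-bis(dihydropyrano)coumaronochromone
Product: 26 8-allyl-7,5'-dihydroxy-bis(dihydropyrano)coumaronochromone, via cyclohexadienone 25 (not isolated)
Conditions: PhNEt2, 200 °C, argon
Reagents that add atoms: none
Why: In this aromatic Claisen rearrangement ([3,3]-sigmatropic shift) C-6 carries the chroman CH2, so the allyl group can end only at C-8, and dienone 25 tautomerises back to the phenol.

Step 18
Reactants: 26 8-allyl-7,5'-dihydroxy-bis(dihydropyrano)coumaronochromone; 27 2-methylbut-2-ene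
Product: 28 7,5'-dihydroxy-8-(3-methylbut-2-enyl)-bis(dihydropyrano)coumaronochromone (target CNP0081329.0)
Conditions: second-generation Grubbs catalyst (5 mol %), 2-methylbut-2-ene (excess), CH2Cl2, 40 °C, sealed tube
Reagents that add atoms: none
Why: Olefin cross-metathesis of the terminal allyl group with excess 2-methylbut-2-ene gives the trisubstituted prenyl alkene, and the ruthenium carbene tolerates free phenols.

**Compound list**

1 | 2,4,6-trihydroxyacetophenone | CC(=O)c1c(O)cc(O)cc1O | starting material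
2 | 1-[2,6-dihydroxy-4-(methoxymethoxy)phenyl]ethanone | CC(=O)c1c(O)cc(OCOC)cc1O | intermediate
3 | 3-methylbut-2-enal (prenal) | CC(C)=CC=O | starting material
4 | 2-acetyl-3-hydroxy-5-(methoxymethoxy)-6-(3-methylbut-2-enylidene)cyclohexa-2,4-dien-1-one (not isolated) | CC(=O)C1=C(O)C=C(OCOC)C(=CC=C(C)C)C1=O | intermediate
5 | 1-[7-hydroxy-5-(methoxymethoxy)-2,2-dimethyl-2H-chromen-8-yl]ethanone | CC(=O)c1c(O)cc(OCOC)c2C=CC(C)(C)Oc12 | intermediate
6 | 1-[7-hydroxy-5-(methoxymethoxy)-2,2-dimethylchroman-8-yl]ethanone | CC(=O)c1c(O)cc(OCOC)c2CCC(C)(C)Oc12 | intermediate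
7 | 2,4-dihydroxybenzaldehyde | O=Cc1ccc(O)cc1O | starting material
8 | 2-hydroxy-3-(3-methylbut-2-enylidene)-4-oxocyclohexa-1,5-diene-1-carbaldehyde (not isolated) | O=CC1=C(O)C(=CC=C(C)C)C(=O)C=C1 | intermediate
9 | 5-hydroxy-2,2-dimethyl-2H-chromene-6-carbaldehyde | O=Cc1ccc2OC(C)(C)C=Cc2c1O | intermediate
10 | 5-hydroxy-2,2-dimethylchroman-6-carbaldehyde | O=Cc1ccc2OC(C)(C)CCc2c1O | intermediate
11 | 8-bromo-5-hydroxy-2,2-dimethylchroman-6-carbaldehyde | O=Cc1cc(Br)c2OC(C)(C)CCc2c1O | intermediate
12 | 8-bromo-5-(methoxymethoxy)-2,2-dimethylchroman-6-carbaldehyde | COCOc1c(C=O)cc(Br)c2OC(C)(C)CCc12 | intermediate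
13 | 5-(methoxymethoxy)-2,2-dimethyl-8-(pinacolboryl)chroman-6-carbaldehyde | COCOc1c(C=O)cc(B3OC(C)(C)C(C)(C)O3)c2OC(C)(C)CCc12 | intermediate
14 | 8-hydroxy-5-(methoxymethoxy)-2,2-dimethylchroman-6-carbaldehyde | COCOc1c(C=O)cc(O)c2OC(C)(C)CCc12 | intermediate
15 | 8-(benzyloxy)-5-(methoxymethoxy)-2,2-dimethylchroman-6-carbaldehyde | COCOc1c(C=O)cc(OCc3ccccc3)c2OC(C)(C)CCc12 | intermediate
16 | (±)-β-hydroxy ketone, aldol adduct of 6 and 15 (not isolated) | COCOc1cc(O)c(C(=O)CC(O)c2cc(OCc3ccccc3)c3OC(C)(C)CCc3c2OCOC)c2OC(C)(C)CCc12 | intermediate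
17 | (E)-chalcone from 6 and 15 | COCOc1cc(O)c(C(=O)/C=C/c2cc(OCc3ccccc3)c3OC(C)(C)CCc3c2OCOC)c2OC(C)(C)CCc12 | intermediate
18 | (±)-2-aryl-3,3-dimethoxypropan-1-one (rearranged acetal) | COCOc1cc(O)c(C(=O)C(C(OC)OC)c2cc(OCc3ccccc3)c3OC(C)(C)CCc3c2OCOC)c2OC(C)(C)CCc12 | intermediate
19 | 5'-benzyloxy-7,2'-bis(methoxymethoxy)-bis(dihydropyrano)isoflavone (not isolated) | COCOc1cc2occ(-c3cc(OCc4ccccc4)c4OC(C)(C)CCc4c3OCOC)c(=O)c2c2OC(C)(C)CCc12 | intermediate
20 | 5'-benzyloxy-7,2'-dihydroxy-bis(dihydropyrano)isoflavone | Oc1cc2occ(-c3cc(OCc4ccccc4)c4OC(C)(C)CCc4c3O)c(=O)c2c2OC(C)(C)CCc12 | intermediate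
21 | 5'-benzyloxy-7-hydroxy-bis(dihydropyrano)coumaronochromone | Oc1cc2oc3oc4c5CCC(C)(C)Oc5c(OCc5ccccc5)cc4c3c(=O)c2c2OC(C)(C)CCc12 | intermediate
22 | 7,5'-dihydroxy-bis(dihydropyrano)coumaronochromone | Oc1cc2oc3oc4c5CCC(C)(C)Oc5c(O)cc4c3c(=O)c2c2OC(C)(C)CCc12 | intermediate
23 | allyl bromide | C=CCBr | starting material
24 | 7-allyloxy-5'-hydroxy-bis(dihydropyrano)coumaronochromone | C=CCOc1cc2oc3oc4c5CCC(C)(C)Oc5c(O)cc4c3c(=O)c2c2OC(C)(C)CCc12 | intermediate
25 | (±)-8-allyl-7-oxo-7,8-dihydro tautomer, ring A cyclohexadienone (not isolated) | C=CCC1C(=O)C2=C(OC(C)(C)CC2)C3=C1OC1=C(C3=O)c3cc(O)c4OC(C)(C)CCc4c3O1 | intermediate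
26 | 8-allyl-7,5'-dihydroxy-bis(dihydropyrano)coumaronochromone | C=CCc1c(O)c2CCC(C)(C)Oc2c2c(=O)c3c(oc12)oc1c4CCC(C)(C)Oc4c(O)cc13 | intermediate
27 | 2-methylbut-2-ene | CC=C(C)C | starting material
28 | 7,5'-dihydroxy-8-prenyl-bis(dihydropyrano)coumaronochromone (achiral) | CC(C)=CCc1c(O)c2c(c3c(=O)c4c(oc13)oc1c3c(c(O)cc14)OC(C)(C)CC3)OC(C)(C)CC2 | target

**Totals**
- Total step count: 18.
- Longest linear sequence: 15 steps (7 to 28, steps 4 to 18).

**Steps most likely to fail**

Step 12 (oxidative aryl shift). Thallium nitrate and the nitric acid it releases may attack the electron-rich rings or loosen a MOM group too early. The fallback sets out from 17 and comes back at 20, and it uses no electrophilic oxidant. The chelated OH of 17 is capped (MOMCl, NaH, DMF) to give the tris-MOM chalcone F1. Weitz–Scheffer epoxidation (H2O2, NaOH, MeOH/THF) gives the racemic trans epoxy ketone F2. BF3·OEt2 in CH2Cl2 at −20 °C opens the benzylic C–O bond and triggers a 1,2-aroyl shift to the α-formyl deoxybenzoin F3. HCl in MeOH then strips the three MOM groups, and the ring A phenol condenses with the aldehyde to give 20.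

Step 14 (DDQ ring closure). The para-alkoxyphenol of ring B may be over-oxidised, or a chroman ring may be dehydrogenated. The fallback sets out from 20 and comes back at 21, and it replaces the dehydrogenation by a substitution. Both phenols are protected again (MOMCl, K2CO3, DMF) to give 19, this time isolated. LDA in THF at −78 °C deprotonates C-2, and C2Cl6 traps the anion as the 2-chloro bis-MOM isoflavone F4. HCl in MeOH frees the 2'-OH, which displaces chloride at C-2 by addition–elimination to give 21.

Step 16 (selective 7-O-allylation). Some 5'-O-allyl or bis-allyl ether may form. The fallback sets out from 22 and comes back at 26, and it separates the two phenols by ester lability.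
- Ac2O in pyridine gives the 7,5'-diacetate F5.
- PhSH with imidazole in NMP at 0 °C removes only the ester of the more acidic 7-phenol and gives the 5'-monoacetate F6.
- A Mitsunobu reaction (allyl alcohol, PPh3, DIAD, THF) gives the 7-O-allyl 5'-acetate F7.
- Claisen rearrangement in PhNEt2 at 200 °C gives the 8-allyl 5'-acetate F8.
- K2CO3 in MeOH at rt gives 26.

**Further compounds**
F1 | step 12 | (E)-chalcone 17 with the ring A phenol also protected as a MOM ether (tris-MOM chalcone) | COCOc1cc(OCOC)c(C(=O)/C=C/c2cc(OCc3ccccc3)c3OC(C)(C)CCc3c2OCOC)c2OC(C)(C)CCc12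
F2 | step 12 | (±)-trans-2,3-epoxy ketone of F1 (one enantiomer drawn) | COCOc1cc(OCOC)c(C(=O)[C@H]4O[C@@H]4c2cc(OCc3ccccc3)c3OC(C)(C)CCc3c2OCOC)c2OC(C)(C)CCc12
F3 | step 12 | (±)-2-aryl-3-aryl-3-oxopropanal (α-formyl deoxybenzoin, tris-MOM) | COCOc1cc(OCOC)c(C(=O)C(C=O)c2cc(OCc3ccccc3)c3OC(C)(C)CCc3c2OCOC)c2OC(C)(C)CCc12
F4 | step 14 | 2-chloro-5'-benzyloxy-7,2'-bis(methoxymethoxy)-bis(dihydropyrano)isoflavone | COCOc1cc2oc(Cl)c(-c3cc(OCc4ccccc4)c4OC(C)(C)CCc4c3OCOC)c(=O)c2c2OC(C)(C)CCc12
F5 | step 16 | 7,5'-diacetoxy-bis(dihydropyrano)coumaronochromone | CC(=O)Oc1cc2oc3oc4c5CCC(C)(C)Oc5c(OC(C)=O)cc4c3c(=O)c2c2OC(C)(C)CCc12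
F6 | step 16 | 5'-acetoxy-7-hydroxy-bis(dihydropyrano)coumaronochromone | Oc1cc2oc3oc4c5CCC(C)(C)Oc5c(OC(C)=O)cc4c3c(=O)c2c2OC(C)(C)CCc12
F7 | step 16 | 5'-acetoxy-7-allyloxy-bis(dihydropyrano)coumaronochromone | C=CCOc1cc2oc3oc4c5CCC(C)(C)Oc5c(OC(C)=O)cc4c3c(=O)c2c2OC(C)(C)CCc12
F8 | step 16 | 5'-acetoxy-8-allyl-7-hydroxy-bis(dihydropyrano)coumaronochromone | C=CCc1c(O)c2CCC(C)(C)Oc2c2c(=O)c3c(oc12)oc1c4CCC(C)(C)Oc4c(OC(C)=O)cc13
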